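**Retrosynthetic overview**
1. Gnetupendin B ⇒ its constitutional isomer, the 3-O-(3,4-dihydroxybenzyl) ether of isorhapontigenin, carried as the bis-TBS ether. The ring A–CH2 bond is delivered from oxygen to the neighbouring ring carbon by an O→C relay through a p-quinone methide.
2. That ether ⇒ aryl–vinyl (Heck) disconnection into a 3-bromo-5-(benzyloxy)phenol and 2-methoxy-4-vinylphenol. This step sets the E alkene.
3. Key disconnection: the aryl–O–CH2 ether C–O bond (Mitsunobu) ⇒ 5-bromoresorcinol + 3,4-bis(TBSO)benzyl alcohol. This bond joins rings A and C in a fixed 1:1 ratio.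
4. The benzyl alcohol ⇒ 3,4-dihydroxybenzaldehyde by one-pot silylation and reduction.
5. No ring is formed, since all three benzene rings are bought. Ring C is joined to ring A first, then ring B is added.

Assumption: the target has no stereocentre and is achiral. Its only stereo-element is the E alkene, so "single enantiomer" is read as the single E isomer.

**Step 1**
Reactants: 1 3,4-dihydroxybenzaldehyde
Product: 3 [3,4-bis(tert-butyldimethylsilyloxy)phenyl]methanol, via bis-silyl aldehyde 2 (not isolated)
Conditions: TBSCl (2.3 equiv), imidazole (4 equiv), DMF, rt, 3 h; then MeOH, NaBH4 (1 equiv), 0 °C, 30 min (one pot)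
Reagents that add atoms: tert-butyldimethylsilyl chloride (TBSCl), CC(C)(C)[Si](C)(C)Cl
Why: Imidazole-promoted silylation caps both phenols, and the NaBH4 1,2-reduction of the aldehyde in the same flask is fast at 0 °C and leaves aryl silyl ethers intact; no stereocentre is formed.

**Step 2**
Reactants: 3 [3,4-bis(tert-butyldimethylsilyloxy)phenyl]methanol; 4 5-bromoresorcinol (5-bromobenzene-1,3-diol)
Product: 5 3-bromo-5-{[3,4-bis(tert-butyldimethylsilyloxy)phenyl]methoxy}phenol
Conditions: PPh3 (1.2 equiv), DIAD (1.2 equiv), 4 (3 equiv, excess recovered), THF, 0 °C → rt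
Reagents that add atoms: none
Why: In this Mitsunobu etherification the primary benzylic alcohol is activated as its oxyphosphonium salt and displaced (SN2) by a phenolic O–H of the symmetric diol, whose excess suppresses the bis-ether, and the C–O bond formed is the fragment-joining bond of the route that fixes one benzyl group per ring A.

**Step 3**
Reactants: 5 3-bromo-5-{[3,4-bis(tert-butyldimethylsilyloxy)phenyl]methoxy}phenol; 6 2-methoxy-4-vinylphenol (4-vinylguaiacol)
Product: 7 (E)-3-{[3,4-bis(tert-butyldimethylsilyloxy)phenyl]methoxy}-5-[2-(4-hydroxy-3-methoxyphenyl)ethenyl]phenol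
Conditions: 6 (1.3 equiv), Pd2(dba)3 (1.5 mol %), P(t-Bu)3·HBF4 (6 mol %), Cy2NMe (2 equiv), BHT (1 mol %), 1,4-dioxane, rt → 45 °C, Ar
Reagents that add atoms: none
Why: In this Mizoroki–Heck reaction the unhindered aryl bromide adds to the electron-rich Pd(0)/P(t-Bu)3 catalyst near room temperature, syn insertion at the terminal alkene carbon and syn β-hydride elimination give the E stilbene, and the weak amine base in a low-polarity solvent spares the aryl silyl ethers and the benzyl ether.

**Step 4**
Reactants: 7 (E)-3-{[3,4-bis(tert-butyldimethylsilyloxy)phenyl]methoxy}-5-[2-(4-hydroxy-3-methoxyphenyl)ethenyl]phenol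
Product: 11 gnetupendin B, via catechol ether 8 (not isolated), via quinone methide 9 (not isolated), via isorhapontigenin 10 (not isolated)
Conditions: TBAF/AcOH (1:1, 2.2 equiv each), degassed THF (0.02 M), 0 °C, 30 min, then 45 °C, Ar; pH 5 aqueous work-up
Reagents that add atoms: none
Why: Proposed new method: a desilylation-triggered O→C benzyl relay in which buffered fluoride first frees the catechol (8), the Bu4NOAc so formed deprotonates the OH para to the CH2–OAr bond, and 1,6-elimination expels the ring A aryloxide to give p-quinone methide 9 and isorhapontigenin 10 in an exact 1:1 ratio, which then recombine; every O-capture (aryloxide or acetate) only gives another p-hydroxybenzyl derivative that re-ionises, whereas attack by a resorcinol ring carbon followed by rearomatisation is irreversible, so the system drains to the C-benzyl compound; two of the three activated ring A carbons (C2 and C6, each ortho to one oxygen and para to the other) give the same product 11, while C4 between the two oxygens is the slow position, as in resorcinol hydroxybenzylation; no acid is present, so the E alkene, the OMe group and the free phenols are untouched; the closest known reaction types are fluoride-triggered quinone methide generation from O-silylated hydroxybenzyl derivatives, the 1,6-elimination of p-hydroxybenzyl ether self-immolative linkers, the C-selective addition of phenolates to p-quinone methides (as in base-catalysed resorcinol–formaldehyde condensation) and the acid-mediated benzyl aryl ether to benzylphenol rearrangement, but a base-triggered transfer of a benzyl group from an aryl ether oxygen to the ring carbon has not been used preparatively.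

**Compound list**
1 | 3,4-dihydroxybenzaldehyde | O=Cc1ccc(O)c(O)c1 | starting material
2 | 3,4-bis(tert-butyldimethylsilyloxy)benzaldehyde (not isolated) | O=Cc1ccc(O[Si](C)(C)C(C)(C)C)c(O[Si](C)(C)C(C)(C)C)c1 | intermediate
3 | [3,4-bis(tert-butyldimethylsilyloxy)phenyl]methanol | OCc1ccc(O[Si](C)(C)C(C)(C)C)c(O[Si](C)(C)C(C)(C)C)c1 | intermediate
4 | 5-bromoresorcinol (5-bromobenzene-1,3-diol) | Oc1cc(O)cc(Br)c1 | starting material
5 | 3-bromo-5-{[3,4-bis(tert-butyldimethylsilyloxy)phenyl]methoxy}phenol | Oc1cc(Br)cc(OCc2ccc(O[Si](C)(C)C(C)(C)C)c(O[Si](C)(C)C(C)(C)C)c2)c1 | intermediate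
6 | 2-methoxy-4-vinylphenol | C=Cc1ccc(O)c(OC)c1 | starting material
7 | (E)-3-{[3,4-bis(tert-butyldimethylsilyloxy)phenyl]methoxy}-5-[2-(4-hydroxy-3-methoxyphenyl)ethenyl]phenol | COc1cc(/C=C/c2cc(O)cc(OCc3ccc(O[Si](C)(C)C(C)(C)C)c(O[Si](C)(C)C(C)(C)C)c3)c2)ccc1O | intermediate
8 | (E)-4-({3-hydroxy-5-[2-(4-hydroxy-3-methoxyphenyl)ethenyl]phenoxy}methyl)benzene-1,2-diol (not isolated) | COc1cc(/C=C/c2cc(O)cc(OCc3ccc(O)c(O)c3)c2)ccc1O | intermediate
9 | 2-hydroxy-4-methylidenecyclohexa-2,5-dien-1-one (p-quinone methide, not isolated) | C=C1C=CC(=O)C(O)=C1 | intermediate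
10 | isorhapontigenin, (E)-5-[2-(4-hydroxy-3-methoxyphenyl)ethenyl]benzene-1,3-diol (not isolated) | COc1cc(/C=C/c2cc(O)cc(O)c2)ccc1O | intermediate
11 | gnetupendin B, (E)-4-(3,4-dihydroxybenzyl)-5-[2-(4-hydroxy-3-methoxyphenyl)ethenyl]benzene-1,3-diol | COc1cc(/C=C/c2cc(O)cc(O)c2Cc2ccc(O)c(O)c2)ccc1O | target

**Total step count:** 4 (step 1 is a one-pot, two-operation sequence).
**Longest linear sequence:** 4 (1 → 3 → 5 → 7 → 11).

**Three steps most likely to fail**

**Risk 1, step 4 (the proposed new step).**
- Quinone methide 9 can escape its partner. That gives crossover products: doubly benzylated material together with free 10.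
- Some attack at C4 and some quinone methide oligomers are also possible.
- The fallback uses only known chemistry. It moves the benzyl transfer to the simple bromide stage and makes it cationic.
- It sets out from 5. Treatment with catalytic Sc(OTf)3 (or 10 % TFA) in CH2Cl2 at 0 °C effects the acid-mediated benzyl aryl ether to benzylphenol rearrangement and gives 4-[3,4-bis(tert-butyldimethylsilyloxy)benzyl]-5-bromobenzene-1,3-diol F1.
- A Heck reaction of this bromide with 6 (Pd2(dba)3, P(t-Bu)3·HBF4, Cy2NMe, dioxane, 70 °C) gives 3'',4''-bis-O-TBS-gnetupendin B F2.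
- Ordinary buffered desilylation (TBAF/AcOH, THF, 0 °C) then comes back to the route at 11.

**Risk 2, step 3.**
- The vinylphenol can polymerise.
- Phenol plus amine can strip a silyl group, which would release the quinone methide prematurely.
- The fallback reverses the order of events, so the alkene is made before the labile ether exists.
- It sets out from 4. A Heck reaction with commercial 4-acetoxy-3-methoxystyrene (Pd(OAc)2, P(o-tol)3, Et3N, MeCN, 85 °C) gives (E)-4-[2-(3,5-dihydroxyphenyl)ethenyl]-2-methoxyphenyl acetate F3.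
- In this compound only the two equivalent resorcinol OH groups are free. Mitsunobu etherification with 3 (PPh3, DIAD, THF, diol in excess) gives the 4'-O-acetyl derivative of 7 F4.
- Aminolysis of the aryl acetate with n-BuNH2 in THF at 0 °C comes back to the route at 7.

**Risk 3, step 2.**
- Mono- versus bis-etherification of the symmetric diol is only statistically controlled.
- The electron-rich oxyphosphonium salt may also C-alkylate the resorcinol.
- The fallback desymmetrises the cheap diol with a protecting group first.
- It sets out from 4. TBSCl (1 equiv) and imidazole in DMF give 3-bromo-5-(tert-butyldimethylsilyloxy)phenol F5.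
- This compound has a single free OH, so the Mitsunobu reaction with 3 gives one ether, tert-butyl(3-bromo-5-{[3,4-bis(tert-butyldimethylsilyloxy)phenyl]methoxy}phenoxy)dimethylsilane F6.
- The Heck reaction with 6 under the step 3 conditions gives the 5-O-TBS derivative of 7 F7.
- Under the step 4 conditions, with 3.3 equiv of TBAF/AcOH, all three silyl groups are removed and the sequence comes back to the route at 8 in the flask.

**Further compounds**
F1 | step 4 | 4-[3,4-bis(tert-butyldimethylsilyloxy)benzyl]-5-bromobenzene-1,3-diol | Oc1cc(O)c(Cc2ccc(O[Si](C)(C)C(C)(C)C)c(O[Si](C)(C)C(C)(C)C)c2)c(Br)c1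
F2 | step 4 | 3'',4''-bis-O-TBS-gnetupendin B, (E)-4-[3,4-bis(tert-butyldimethylsilyloxy)benzyl]-5-[2-(4-hydroxy-3-methoxyphenyl)ethenyl]benzene-1,3-diol | COc1cc(/C=C/c2cc(O)cc(O)c2Cc2ccc(O[Si](C)(C)C(C)(C)C)c(O[Si](C)(C)C(C)(C)C)c2)ccc1O
F3 | step 3 | (E)-4-[2-(3,5-dihydroxyphenyl)ethenyl]-2-methoxyphenyl acetate | COc1cc(/C=C/c2cc(O)cc(O)c2)ccc1OC(C)=O
F4 | step 3 | 4'-O-acetyl derivative of 7, (E)-4-[2-(3-{[3,4-bis(tert-butyldimethylsilyloxy)phenyl]methoxy}-5-hydroxyphenyl)ethenyl]-2-methoxyphenyl acetate | COc1cc(/C=C/c2cc(O)cc(OCc3ccc(O[Si](C)(C)C(C)(C)C)c(O[Si](C)(C)C(C)(C)C)c3)c2)ccc1OC(C)=O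
F5 | step 2 | 3-bromo-5-(tert-butyldimethylsilyloxy)phenol | CC(C)(C)[Si](C)(C)Oc1cc(O)cc(Br)c1
F6 | step 2 | tert-butyl(3-bromo-5-{[3,4-bis(tert-butyldimethylsilyloxy)phenyl]methoxy}phenoxy)dimethylsilane | CC(C)(C)[Si](C)(C)Oc1cc(Br)cc(OCc2ccc(O[Si](C)(C)C(C)(C)C)c(O[Si](C)(C)C(C)(C)C)c2)c1
F7 | step 2 | 5-O-TBS derivative of 7, (E)-4-[2-(3-{[3,4-bis(tert-butyldimethylsilyloxy)phenyl]methoxy}-5-(tert-butyldimethylsilyloxy)phenyl)ethenyl]-2-methoxyphenol | COc1cc(/C=C/c2cc(O[Si](C)(C)C(C)(C)C)cc(OCc3ccc(O[Si](C)(C)C(C)(C)C)c(O[Si](C)(C)C(C)(C)C)c3)c2)ccc1O
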